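**Assumption:** the SMILES is taken as the full definition of CNP0113954.1 (1R,3S,4S,6R,7S,8R,10S; cis-1,10-epoxide; angelate ester); germacrane numbering (C1–C10 ring, C11–C13 on C7, C14 on C10, C15 on C4) is used for all ten-membered-ring compounds.

## Retrosynthetic overview

1. Target ⇐ syn-dihydroxylation of the 3E alkene, preceded by C8 angeloylation, C11 methylenation and C8-OH-directed epoxidation of the 1(10)Z alkene of a germacradien-12,6-olide.
2. γ-Lactone ⇐ keto ester: C6–Si → C6–OH with retention, then lactonisation; the C7–C11 bond comes from alkylation of the rearrangement enolate.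
3. Ten-membered ring ⇐ trans-1,2-dialkenylcyclohexenol by anionic oxy-Cope rearrangement (C5–C6 bond formed; the cyclohexene alkene becomes the 1(10)Z alkene, the isopropenyl group the 3E alkene).
4. Cyclohexenone ⇐ (S)-carvone by 1,2-carbonyl transposition through a vinyl epoxide.
5. Ring order: cyclohexene (bought) → ten-membered carbocycle → γ-lactone → oxirane.

## Route

Step 1
Reactants: 1 (S)-(+)-carvone
Product: 3 (5R,6R)-6-bromo-2-methyl-5-(prop-1-en-2-yl)cyclohex-2-en-1-one, via trimethylsilyl dienol ether 2 (not isolated)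
Conditions: LiN(iPr)2, THF, −78 °C; Me3SiCl; then NBS, −78 → 0 °C
Reagents that add atoms: N-bromosuccinimide, BrN1C(=O)CCC1=O
Why: Kinetic deprotonation at C6 gives the cross-conjugated dienolate, whose silyl dienol ether is brominated by NBS at its terminus (α′-bromination of a silyl enol ether) anti to the neighbouring isopropenyl group, so bromine is set trans to the carvone stereocentre.

Step 2
Reactants: 3 (5R,6R)-6-bromo-2-methyl-5-(prop-1-en-2-yl)cyclohex-2-en-1-one
Product: 5 (1R,5R,6S)-2-methyl-5-(prop-1-en-2-yl)-7-oxabicyclo[4.1.0]hept-2-ene, via bromohydrin 4 (not isolated)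
Conditions: NaBH4, CeCl3·7H2O, MeOH, −78 → 0 °C; then K2CO3, rt
Reagents that add atoms: none
Why: Luche 1,2-reduction gives the trans-bromohydrin (carbinol cis to isopropenyl), and K2CO3 closes the oxirane by intramolecular Williamson SN2 displacement with inversion at C6, so the epoxide is cis to the isopropenyl group.

Step 3
Reactants: 5 (1R,5R,6S)-2-methyl-5-(prop-1-en-2-yl)-7-oxabicyclo[4.1.0]hept-2-ene
Product: 6 (6R)-3-methyl-6-(prop-1-en-2-yl)cyclohex-3-en-1-one
Conditions: Pd(PPh3)4 (3 mol %), CH2Cl2, 0 °C → rt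
Reagents that add atoms: none
Why: Pd(PPh3)4 ionises the allylic C–O bond of the diene monoepoxide to a π-allylpalladium alkoxide that collapses by 1,2-hydride shift to the β,γ-unsaturated ketone (redox-neutral vinyl epoxide isomerisation), a net 1,2-carbonyl transposition under neutral conditions that leaves the now α-stereocentre untouched.

Step 4
Reactants: 7 (E)-1,2-bis(tributylstannyl)ethene
Product: 9 benzyl(dimethyl)[(E)-2-(tributylstannyl)ethenyl]silane, via stannylvinyllithium 8 (not isolated)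
Conditions: n-BuLi (1.0 equiv), THF, −78 °C; BnMe2SiCl, −78 °C → rt
Reagents that add atoms: benzylchlorodimethylsilane, C[Si](C)(Cl)Cc1ccccc1
Why: Tin–lithium exchange of one stannyl group proceeds with retention of the E geometry and the vinyllithium is silylated at carbon; no stereocentre is formed.

Step 5
Reactants: 6 (6R)-3-methyl-6-(prop-1-en-2-yl)cyclohex-3-en-1-one, 9 benzyl(dimethyl)[(E)-2-(tributylstannyl)ethenyl]silane
Product: 12 (1R,6R)-1-{(E)-2-[benzyl(dimethyl)silyl]ethenyl}-3-methyl-6-(prop-1-en-2-yl)cyclohex-3-en-1-ol, via silylvinyllithium 10 (not isolated), via silylvinylcerium dichloride 11 (not isolated)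
Conditions: 9, n-BuLi, THF, −78 °C; CeCl3, −78 °C; then 6, −78 °C; H2O work-up
Reagents that add atoms: none
Why: A second tin–lithium exchange and transmetalation to the weakly basic organocerium allow clean 1,2-addition to the enolisable ketone, the bulky alkenyl nucleophile entering anti to the adjacent isopropenyl group so that the new carbinol centre (1R) carries the two alkenyl groups trans.

Step 6
Reactants: 12 (1R,6R)-1-{(E)-2-[benzyl(dimethyl)silyl]ethenyl}-3-methyl-6-(prop-1-en-2-yl)cyclohex-3-en-1-ol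
Product: 15 ethyl 2-{(1R,2R,4E,7Z)-2-[benzyl(dimethyl)silyl]-4,8-dimethyl-10-oxocyclodeca-4,7-dien-1-yl}acetate, via potassium alkoxide 13 (not isolated), via potassium enolate 14 (not isolated)
Conditions: KH (1.1 equiv), 18-crown-6, THF, 0 °C → rt; then ICH2CO2Et, −78 → −20 °C
Reagents that add atoms: ethyl iodoacetate, CCOC(=O)CI
Why: The potassium alkoxide undergoes anionic oxy-Cope rearrangement ([3,3]-sigmatropic) through a chair transition state with both alkenyl arms equatorial, which forms the C5–C6 bond and the ten-membered ring, gives the 3E alkene, keeps the cyclohexene alkene as the 1(10)Z alkene and transfers the chirality of the carvone-derived centre to C6 (equatorial E-silyl group), after which the regiodefined enolate is C-alkylated on its outer face anti to silicon to set C7.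

Step 7
Reactants: 15 ethyl 2-{(1R,2R,4E,7Z)-2-[benzyl(dimethyl)silyl]-4,8-dimethyl-10-oxocyclodeca-4,7-dien-1-yl}acetate
Product: 18 (6R,7S)-8-oxo-13-norgermacra-1(10)Z,3E-dien-12,6-olide, via silanol 16 (not isolated), via hydroxy ester 17 (not isolated)
Conditions: Bu4NF, THF, 0 °C, 15 min; then KHCO3, 30% H2O2, MeOH/THF, rt
Reagents that add atoms: hydrogen peroxide, OO
Why: Fluoride cleaves the benzyl–silicon bond and Tamao–Fleming oxidation replaces silicon by hydroxyl with retention at C6, the γ-hydroxy ester then closing to the trans-fused γ-lactone, whose C6–O bond lies orthogonal to the C7 enol π-system and so resists β-elimination.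

Step 8
Reactants: 18 (6R,7S)-8-oxo-13-norgermacra-1(10)Z,3E-dien-12,6-olide
Product: 19 (6R,7R,8R)-8-hydroxy-13-norgermacra-1(10)Z,3E-dien-12,6-olide
Conditions: NaBH4, CeCl3·7H2O, MeOH/THF, −78 °C
Reagents that add atoms: none
Why: Hydride reduction under Luche conditions (non-basic, so no translactonisation and no conjugation of the 1(10) alkene) attacks the C8 ketone from the open outer face anti to the lactone C11 branch, giving the 8R alcohol with H7 and H8 cis.

Step 9
Reactants: 19 (6R,7R,8R)-8-hydroxy-13-norgermacra-1(10)Z,3E-dien-12,6-olide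
Product: 20 (1R,6R,7R,8R,10S)-1,10-epoxy-8-hydroxy-13-norgermacr-3E-en-12,6-olide
Conditions: VO(acac)2 (5 mol %), t-BuOOH, CH2Cl2, 0 °C → rt
Reagents that add atoms: tert-butyl hydroperoxide, CC(C)(C)OO
Why: Vanadium-catalysed hydroxyl-directed epoxidation delivers oxygen through the homoallylic vanadate to the 1(10)Z alkene on the face syn to the C8 hydroxyl (1R,10S, cis-epoxide), while the 3E alkene has no through-bond tether to the hydroxyl and is left untouched.

Step 10
Reactants: 20 (1R,6R,7R,8R,10S)-1,10-epoxy-8-hydroxy-13-norgermacr-3E-en-12,6-olide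
Product: 23 (1R,6R,7R,8R,10S)-1,10-epoxy-8-hydroxygermacra-3E,11(13)-dien-12,6-olide, via Mannich base 21 (not isolated), via trimethylammonium iodide 22 (not isolated)
Conditions: LiN(iPr)2 (2.5 equiv, inverse addition), THF, −78 °C; Me2N=CH2+ I− (Eschenmoser's salt), −78 → 0 °C; then MeI, MeOH, rt; then aq. NaHCO3, EtOAc, rt
Reagents that add atoms: Eschenmoser's salt, C=[N+](C)C.[I-]
Why: The alkoxide–lactone enolate dianion undergoes Mannich reaction with Eschenmoser's salt at C11, and quaternisation followed by base-induced elimination of trimethylamine gives the exocyclic α-methylene lactone, the transient C11 centre being destroyed.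

Step 11
Reactants: 23 (1R,6R,7R,8R,10S)-1,10-epoxy-8-hydroxygermacra-3E,11(13)-dien-12,6-olide, 24 angelic acid
Product: 26 (1R,6R,7S,8R,10S)-8-angeloyloxy-1,10-epoxygermacra-3E,11(13)-dien-12,6-olide, via mixed anhydride 25 (not isolated)
Conditions: 24, 2,4,6-Cl3C6H2COCl, Et3N, PhMe, rt; then 23, 80 °C
Reagents that add atoms: none
Why: Yamaguchi esterification through the mixed anhydride acylates the hindered secondary C8 alcohol without DMAP, which keeps the Z (angelate) geometry and leaves all stereocentres unchanged.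

Step 12
Reactants: 26 (1R,6R,7S,8R,10S)-8-angeloyloxy-1,10-epoxygermacra-3E,11(13)-dien-12,6-olide
Product: 27 (1R,3S,4S,6R,7S,8R,10S)-8-angeloyloxy-1,10-epoxy-3,4-dihydroxygermacr-11(13)-en-12,6-olide (CNP0113954.1)
Conditions: OsO4 (5 mol %), NMO (1.1 equiv), acetone/H2O, 0 °C
Reagents that add atoms: N-methylmorpholine N-oxide, C[N+]1([O-])CCOCC1; water, O
Why: Upjohn dihydroxylation: OsO4 adds suprafacially to the strained, electron-rich 3E trisubstituted alkene faster than to the two conjugated alkenes, on its outer face in the ring conformer inherited from the chair rearrangement (C15 syn to H6), giving the 3S,4S syn-diol.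

## Compound list

1 | (S)-(+)-carvone, (5S)-2-methyl-5-(prop-1-en-2-yl)cyclohex-2-en-1-one | CC1=CC[C@@H](CC1=O)C(C)=C | starting material
2 | trimethyl{[(3S)-6-methyl-3-(prop-1-en-2-yl)cyclohexa-1,5-dien-1-yl]oxy}silane | CC1=CC[C@@H](C=C1O[Si](C)(C)C)C(C)=C | intermediate
3 | (5R,6R)-6-bromo-2-methyl-5-(prop-1-en-2-yl)cyclohex-2-en-1-one (Br trans to isopropenyl) | CC1=CC[C@@H]([C@@H](Br)C1=O)C(C)=C | intermediate
4 | (1R,5R,6R)-6-bromo-2-methyl-5-(prop-1-en-2-yl)cyclohex-2-en-1-ol (trans-bromohydrin) | CC1=CC[C@@H]([C@@H](Br)[C@@H]1O)C(C)=C | intermediate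
5 | (1R,5R,6S)-2-methyl-5-(prop-1-en-2-yl)-7-oxabicyclo[4.1.0]hept-2-ene (epoxide cis to isopropenyl) | CC1=CC[C@H](C(C)=C)[C@@H]2O[C@H]12 | intermediate
6 | (6R)-3-methyl-6-(prop-1-en-2-yl)cyclohex-3-en-1-one | CC1=CC[C@H](C(C)=C)C(=O)C1 | intermediate
7 | (E)-1,2-bis(tributylstannyl)ethene | CCCC[Sn](CCCC)(CCCC)/C=C/[Sn](CCCC)(CCCC)CCCC | starting material
8 | [(E)-2-(tributylstannyl)ethenyl]lithium | [Li]/C=C/[Sn](CCCC)(CCCC)CCCC | intermediate
9 | benzyl(dimethyl)[(E)-2-(tributylstannyl)ethenyl]silane | C[Si](C)(Cc1ccccc1)/C=C/[Sn](CCCC)(CCCC)CCCC | intermediate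
10 | {(E)-2-[benzyl(dimethyl)silyl]ethenyl}lithium | [Li]/C=C/[Si](C)(C)Cc1ccccc1 | intermediate
11 | {(E)-2-[benzyl(dimethyl)silyl]ethenyl}cerium dichloride | Cl[Ce](Cl)/C=C/[Si](C)(C)Cc1ccccc1 | intermediate
12 | (1R,6R)-1-{(E)-2-[benzyl(dimethyl)silyl]ethenyl}-3-methyl-6-(prop-1-en-2-yl)cyclohex-3-en-1-ol (alkenyl groups trans) | CC1=CC[C@H](C(C)=C)[C@@](O)(/C=C/[Si](C)(C)Cc2ccccc2)C1 | intermediate
13 | potassium (1R,6R)-1-{(E)-2-[benzyl(dimethyl)silyl]ethenyl}-3-methyl-6-(prop-1-en-2-yl)cyclohex-3-en-1-olate | CC1=CC[C@H](C(C)=C)[C@@]([O-])(/C=C/[Si](C)(C)Cc2ccccc2)C1.[K+] | intermediate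
14 | potassium (1Z,3R,5E,8Z)-3-[benzyl(dimethyl)silyl]-5,9-dimethylcyclodeca-1,5,8-trien-1-olate | [K+].[O-]/C1=C\[C@H]([Si](C)(C)Cc2ccccc2)C/C(C)=C/C/C=C(C)\C1 | intermediate
15 | ethyl 2-{(1R,2R,4E,7Z)-2-[benzyl(dimethyl)silyl]-4,8-dimethyl-10-oxocyclodeca-4,7-dien-1-yl}acetate | CCOC(=O)C[C@H]1[C@H]([Si](C)(C)Cc2ccccc2)C/C(C)=C/C/C=C(C)\CC1=O | intermediate
16 | ethyl 2-{(1R,2R,4E,7Z)-2-[hydroxy(dimethyl)silyl]-4,8-dimethyl-10-oxocyclodeca-4,7-dien-1-yl}acetate | CCOC(=O)C[C@H]1[C@H]([Si](C)(C)O)C/C(C)=C/C/C=C(C)\CC1=O | intermediate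
17 | ethyl 2-[(1S,2R,4E,7Z)-2-hydroxy-4,8-dimethyl-10-oxocyclodeca-4,7-dien-1-yl]acetate | CCOC(=O)C[C@H]1[C@H](O)C/C(C)=C/C/C=C(C)\CC1=O | intermediate
18 | (6R,7S)-8-oxo-13-norgermacra-1(10)Z,3E-dien-12,6-olide (trans-fused lactone) | O=C1C[C@H]2[C@H](O1)C/C(C)=C/C/C=C(C)\CC2=O | intermediate
19 | (6R,7R,8R)-8-hydroxy-13-norgermacra-1(10)Z,3E-dien-12,6-olide | O=C1C[C@H]2[C@H](O1)C/C(C)=C/C/C=C(C)\C[C@H]2O | intermediate
20 | (1R,6R,7R,8R,10S)-1,10-epoxy-8-hydroxy-13-norgermacr-3E-en-12,6-olide | O=C1C[C@H]2[C@H](O1)C/C(C)=C/C[C@H]3O[C@@]3(C)C[C@H]2O | intermediate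
21 | (1R,6R,7R,8R,10S,11RS)-13-(dimethylamino)-1,10-epoxy-8-hydroxygermacr-3E-en-12,6-olide | CN(C)CC1C(=O)O[C@@H]2C/C(C)=C/C[C@H]3O[C@@]3(C)C[C@@H](O)[C@@H]12 | intermediate
22 | trimethylammonium iodide of 21 (N-methyl quaternary salt) | C[N+](C)(C)CC1C(=O)O[C@@H]2C/C(C)=C/C[C@H]3O[C@@]3(C)C[C@@H](O)[C@@H]12.[I-] | intermediate
23 | (1R,6R,7R,8R,10S)-1,10-epoxy-8-hydroxygermacra-3E,11(13)-dien-12,6-olide | C=C1C(=O)O[C@@H]2C/C(C)=C/C[C@H]3O[C@@]3(C)C[C@@H](O)[C@@H]12 | intermediate
24 | angelic acid, (Z)-2-methylbut-2-enoic acid | C/C=C(/C)C(=O)O | starting material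
25 | (Z)-2-methylbut-2-enoic 2,4,6-trichlorobenzoic anhydride | C/C=C(/C)C(=O)OC(=O)c1c(Cl)cc(Cl)cc1Cl | intermediate
26 | (1R,6R,7S,8R,10S)-8-angeloyloxy-1,10-epoxygermacra-3E,11(13)-dien-12,6-olide | C=C1C(=O)O[C@@H]2C/C(C)=C/C[C@H]3O[C@@]3(C)C[C@@H](OC(=O)/C(C)=C\C)[C@@H]12 | intermediate
27 | (1R,3S,4S,6R,7S,8R,10S)-8-angeloyloxy-1,10-epoxy-3,4-dihydroxygermacr-11(13)-en-12,6-olide (CNP0113954.1) | C=C1C(=O)O[C@@H]2C[C@](C)(O)[C@@H](O)C[C@H]3O[C@@]3(C)C[C@@H](OC(=O)/C(C)=C\C)[C@@H]12 | target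

## Step count and risks

Total step count: 12 (11 in the main line from 1, plus step 4 for reagent 9).
Longest linear sequence: 11 steps (1 → 27 through steps 1–3 and 5–12).

**Step 6 (oxy-Cope rearrangement and enolate alkylation in one pot).** The risks are O-alkylation, over-alkylation, and base-induced conjugation of the 1(10) alkene in the product ketone. The fallback separates the two events and makes the C7–C11 bond by carbene transfer instead of enolate alkylation. It sets out from 12: KH/18-crown-6 as before, but enolate 14 is quenched at −78 °C with Me3SiCl to give the trimethylsilyl enol ether F1. Cu(acac)2-catalysed cyclopropanation with ethyl diazoacetate takes place on the electron-rich enol ether from its outer face and gives the siloxycyclopropane ester F2. Et3N·3HF opens this donor–acceptor cyclopropane to the γ-keto ester, and the route is rejoined at 15.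

**Step 10 (methylenation of the unprotected hydroxy lactone).** The C8 alkoxide can translactonise to the 12,8-olide before the lactone enolate forms. The fallback masks the alcohol and sets out from 20: Et3SiCl/imidazole gives the 8-O-triethylsilyl ether F3. LiN(iPr)2 (1.1 equiv) and Eschenmoser's salt give the Mannich base F4, MeI gives its methiodide F5, and aq. NaHCO3 gives the α-methylene lactone silyl ether F6. HF·pyridine buffered with pyridine removes the silyl group, and the route is rejoined at 23.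

**Step 12 (last-step dihydroxylation).** The facial selectivity rests on a conformational argument, not a directing group, and the two conjugated alkenes are also present. The fallback introduces the diol one stage earlier, by hydrogen-bond delivery from the C8 hydroxyl, which lies across the ring from C3=C4. It sets out from 23: stoichiometric OsO4·TMEDA in CH2Cl2 at −78 °C (directed dihydroxylation), then aq. NaHSO3, gives the 3,4,8-triol F7. PhB(OH)2 ties the 3,4-diol as the cyclic phenylboronate F8, leaving only the C8 hydroxyl free. Yamaguchi acylation with 24 as in step 11 gives the boronate-protected angelate F9. Exchange with pinacol releases the diol, and the route ends at 27.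

## Further compounds

F1 | step 6 | {[(1Z,3R,5E,8Z)-3-[benzyl(dimethyl)silyl]-5,9-dimethylcyclodeca-1,5,8-trien-1-yl]oxy}trimethylsilane | C[Si](C)(C)O/C1=C\[C@H]([Si](C)(C)Cc2ccccc2)C/C(C)=C/C/C=C(C)\C1
F2 | step 6 | ethyl (3Z,6E)-9-[benzyl(dimethyl)silyl]-3,7-dimethyl-1-[(trimethylsilyl)oxy]bicyclo[8.1.0]undeca-3,6-diene-11-carboxylate | CCOC(=O)C1[C@H]2[C@H]([Si](C)(C)Cc3ccccc3)C/C(C)=C/C/C=C(C)\C[C@]12O[Si](C)(C)C
F3 | step 10 | (1R,6R,7S,8R,10S)-1,10-epoxy-8-(triethylsilyloxy)-13-norgermacr-3E-en-12,6-olide | O=C1C[C@H]2[C@H](O1)C/C(C)=C/C[C@H]3O[C@@]3(C)C[C@H]2O[Si](CC)(CC)CC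
F4 | step 10 | 13-(dimethylamino)-1,10-epoxy-8-(triethylsilyloxy)germacr-3E-en-12,6-olide (C11 epimers) | CN(C)CC1C(=O)O[C@@H]2C/C(C)=C/C[C@H]3O[C@@]3(C)C[C@@H](O[Si](CC)(CC)CC)[C@@H]12
F5 | step 10 | trimethylammonium iodide of F4 | C[N+](C)(C)CC1C(=O)O[C@@H]2C/C(C)=C/C[C@H]3O[C@@]3(C)C[C@@H](O[Si](CC)(CC)CC)[C@@H]12.[I-]
F6 | step 10 | 1,10-epoxy-8-(triethylsilyloxy)germacra-3E,11(13)-dien-12,6-olide | C=C1C(=O)O[C@@H]2C/C(C)=C/C[C@H]3O[C@@]3(C)C[C@@H](O[Si](CC)(CC)CC)[C@@H]12
F7 | step 12 | (1R,3S,4S,6R,7R,8R,10S)-1,10-epoxy-3,4,8-trihydroxygermacr-11(13)-en-12,6-olide | C=C1C(=O)O[C@@H]2C[C@](C)(O)[C@@H](O)C[C@H]3O[C@@]3(C)C[C@@H](O)[C@@H]12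
F8 | step 12 | 3,4-O-(phenylboranediyl) derivative of F7 | C=C1C(=O)O[C@@H]2C[C@](C)(O4)[C@@H](OB4c5ccccc5)C[C@H]3O[C@@]3(C)C[C@@H](O)[C@@H]12
F9 | step 12 | 8-O-angeloyl 3,4-O-(phenylboranediyl) derivative of F7 | C=C1C(=O)O[C@@H]2C[C@](C)(O4)[C@@H](OB4c5ccccc5)C[C@H]3O[C@@]3(C)C[C@@H](OC(=O)/C(C)=C\C)[C@@H]12
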